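**Plan**
- The retrosynthesis first removes three O‑methyl groups and one O‑silyl group. It then dismantles ring D at three C–C bonds (C4–C3, C2–C1, C1–C6), which leads back to a 4‑arylbut‑1‑yne, one CO ligand and a β‑silylvinyl methoxycarbene of chromium.
- Enabling feature: ring D is a benzene‑1,4‑diol with the ethylene bridge at C2. C1–O comes from CO and C4–O, para to it, is the carbene carbon. C2–C3 is the alkyne with its substituent next to C1, and the bare C5–C6 edge is the vinyl group.
- Earlier cuts are the CH2–CH2 bond of the C/D bridge (benzylic bromide plus propargyl anion), the ring B–O bond of the diaryl ether (Ullmann) and the A/B bridge (olefination, then reduction).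
- In the forward direction rings A, B and C are purchased arenes. They are joined A–B, then B–O–C, ring C is extended by three carbons, and ring D is the only ring built, and it is built last.
- The target has no stereocentre and no stereogenic double bond. The E alkenes met on the way are either reduced or absorbed into ring D.

Key step: step 8

Assumption: in the dienone that precedes aromatisation of ring D the SiMe3 group, not the hydrogen, moves to oxygen, so the benzannulation product is drawn as the aryl trimethylsilyl ether. Its C‑silylated phenol isomer would be converted to the same phenol by the acid of step 9.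

**Step 1**
Reactants: 1 diethyl (3-methoxybenzyl)phosphonate; 2 4-bromobenzaldehyde
Product: 3 (E)-1-bromo-4-[2-(3-methoxyphenyl)ethenyl]benzene
Conditions: KOtBu, THF, 0 °C to rt; then 1 M HCl
Reagents that add atoms: none
Why: Horner–Wadsworth–Emmons olefination of a non-enolisable aryl aldehyde with a benzylic phosphonate anion is dependable and E-selective, and the alkene geometry is erased in the next step in any case.

**Step 2**
Reactants: 3 (E)-1-bromo-4-[2-(3-methoxyphenyl)ethenyl]benzene
Product: 4 1-bromo-4-[2-(3-methoxyphenyl)ethyl]benzene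
Conditions: TsNHNH2 (excess), NaOAc buffer, THF/H2O, reflux
Reagents that add atoms: none
Why: Diimide reduction delivers H2 concertedly to the C=C bond only, so the aryl bromide that hydrogenation over Pd would endanger should survive.

**Step 3**
Reactants: 4 1-bromo-4-[2-(3-methoxyphenyl)ethyl]benzene; 5 isovanillin (3-hydroxy-4-methoxybenzaldehyde)
Product: 6 4-methoxy-3-{4-[2-(3-methoxyphenyl)ethyl]phenoxy}benzaldehyde
Conditions: CuI (10 mol %), N,N-dimethylglycine hydrochloride (30 mol %), Cs2CO3, 1,4-dioxane, 90 °C, Ar
Reagents that add atoms: none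
Why: In this ligand-accelerated Ullmann diaryl ether synthesis the monovalent copper phenoxide of 5 engages the aryl bromide at a temperature where the non-enolisable aldehyde and the methyl ethers are inert.

**Step 4**
Reactants: 6 4-methoxy-3-{4-[2-(3-methoxyphenyl)ethyl]phenoxy}benzaldehyde
Product: 7 (4-methoxy-3-{4-[2-(3-methoxyphenyl)ethyl]phenoxy}phenyl)methanol
Conditions: NaBH4, MeOH/THF, 0 °C
Reagents that add atoms: none
Why: Borohydride reduction of an aryl aldehyde should be clean because the molecule holds no other reducible group.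

**Step 5**
Reactants: 7 (4-methoxy-3-{4-[2-(3-methoxyphenyl)ethyl]phenoxy}phenyl)methanol
Product: 8 4-(bromomethyl)-1-methoxy-2-{4-[2-(3-methoxyphenyl)ethyl]phenoxy}benzene
Conditions: PBr3, CH2Cl2, 0 °C; used at once without chromatography
Reagents that add atoms: phosphorus tribromide, BrP(Br)Br
Why: Bromide displaces the phosphite ester of the benzylic alcohol, the para methoxy group makes this fast at 0 °C, and the reactive bromide is therefore not stored.

**Step 6**
Reactants: 8 4-(bromomethyl)-1-methoxy-2-{4-[2-(3-methoxyphenyl)ethyl]phenoxy}benzene; 9 1-(trimethylsilyl)propyne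
Product: 12 4-(but-3-yn-1-yl)-1-methoxy-2-{4-[2-(3-methoxyphenyl)ethyl]phenoxy}benzene, via 3-lithio-1-(trimethylsilyl)propyne 10 (not isolated), via C-silylated butynylarene 11 (not isolated)
Conditions: 9, n-BuLi, THF, −78 °C; 8 added, −78 to 0 °C; then MeOH, K2CO3 (cat.), rt
Reagents that add atoms: none
Why: In this SN2 alkylation of a propargylic organolithium the silyl cap blocks the acetylenic end and suppresses allene formation, and base-catalysed methanolysis of the C(sp)–Si bond in the same flask then frees the terminal alkyne.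

**Step 7**
Reactants: 13 (E)-(2-bromovinyl)trimethylsilane; 14 chromium hexacarbonyl Cr(CO)6
Product: 17 pentacarbonyl[(E)-1-methoxy-3-(trimethylsilyl)prop-2-en-1-ylidene]chromium, via (E)-2-(trimethylsilyl)vinyllithium 15 (not isolated), via lithium acylchromate 16 (not isolated)
Conditions: t-BuLi (2 equiv), Et2O, −78 °C; Cr(CO)6, Et2O, −78 °C to rt; solvent exchange; Me3OBF4, CH2Cl2, 0 °C to rt
Reagents that add atoms: trimethyloxonium tetrafluoroborate, C[O+](C)C.F[B-](F)(F)F
Why: This Fischer carbene synthesis combines bromine–lithium exchange with retention of the E geometry, addition of the vinyllithium to a CO ligand and O-methylation of the acylate, and the β-silyl group shields the complex from the conjugate-addition polymerisation that makes the parent vinyl complex unusable.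

**Step 8**
Reactants: 12 4-(but-3-yn-1-yl)-1-methoxy-2-{4-[2-(3-methoxyphenyl)ethyl]phenoxy}benzene; 17 pentacarbonyl[(E)-1-methoxy-3-(trimethylsilyl)prop-2-en-1-ylidene]chromium
Product: 19 {4-methoxy-2-[2-(4-methoxy-3-{4-[2-(3-methoxyphenyl)ethyl]phenoxy}phenyl)ethyl]phenoxy}trimethylsilane, via tricarbonylchromium complex of ring D 18 (not isolated)
Conditions: 17 (1.3 equiv), degassed THF, 50 °C, Ar; then Et2O, air, visible light, rt; filtration through Celite, crude carried on
Reagents that add atoms: none
Why: This is a Dötz benzannulation of an alkenyl Fischer carbene complex with a terminal alkyne: thermal loss of one cis CO from 17 frees a site on zerovalent chromium, the triple bond of 12 binds and inserts into Cr=C (bond 1, carbene carbon to terminal alkyne carbon), and a CO ligand migrates onto the new carbene carbon (bond 2) to give a chromium-bound dienylketene. Ring D then closes by 6π electrocyclisation of that ketene, its central carbon bonding to the silyl-bearing vinyl carbon (bond 3), which gives a cyclohexa-2,4-dienone. The one sp3 carbon of this dienone carries H and SiMe3, and a 1,3 shift of silicon to the carbonyl oxygen aromatises the ring, so the CO-derived oxygen appears as OSiMe3 and the carbene-derived oxygen as OMe, para to each other. The only selectivity needed is the direction of alkyne insertion, and it is steric: the substituted alkyne carbon stays away from the carbene substituents and ends beside the CO-derived carbon, a preference that is largest for a terminal alkyne (H against CH2CH2Ar), so the bridge lies ortho to OSiMe3 and meta to OMe. Alkenyl complexes in THF favour CO insertion over five-membered ring formation, rings A to C offer only aryl ethers and CH2 groups that leave the metal alone, and no stereocentre is created. The Cr(CO)3 fragment left on ring D in 18 is removed by air and light, the usual oxidative demetalation of arene tricarbonyl complexes.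

**Step 9**
Reactants: 19 {4-methoxy-2-[2-(4-methoxy-3-{4-[2-(3-methoxyphenyl)ethyl]phenoxy}phenyl)ethyl]phenoxy}trimethylsilane
Product: 20 4-methoxy-2-[2-(4-methoxy-3-{4-[2-(3-methoxyphenyl)ethyl]phenoxy}phenyl)ethyl]phenol
Conditions: TFA, CH2Cl2, 0 °C to rt; aqueous work-up; chromatography
Reagents that add atoms: none
Why: Acid cleavage of an aryl trimethylsilyl ether is fast, the same acid would also remove any silicon left on carbon by ipso protonation ortho to the phenol oxygen (protodesilylation), and the product is the first ring D compound robust enough to purify.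

**Step 10**
Reactants: 20 4-methoxy-2-[2-(4-methoxy-3-{4-[2-(3-methoxyphenyl)ethyl]phenoxy}phenyl)ethyl]phenol
Product: 21 2-[2-(4-hydroxy-3-{4-[2-(3-hydroxyphenyl)ethyl]phenoxy}phenyl)ethyl]benzene-1,4-diol (CNP0300581.0)
Conditions: BBr3 (6 equiv), CH2Cl2, −78 °C to rt; degassed ice-water, Ar
Reagents that add atoms: none
Why: Lewis acid demethylation of aryl methyl ethers with BBr3 (boron binds the oxygen, bromide attacks CH3) leaves the diaryl ether and both bridges intact, and work-up under argon protects the hydroquinone ring D from air oxidation.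

**Compound list**
1 | diethyl (3-methoxybenzyl)phosphonate | CCOP(=O)(Cc1cccc(OC)c1)OCC | starting material
2 | 4-bromobenzaldehyde | O=Cc1ccc(Br)cc1 | starting material
3 | (E)-1-bromo-4-[2-(3-methoxyphenyl)ethenyl]benzene | COc1cccc(/C=C/c2ccc(Br)cc2)c1 | intermediate
4 | 1-bromo-4-[2-(3-methoxyphenyl)ethyl]benzene | COc1cccc(CCc2ccc(Br)cc2)c1 | intermediate
5 | isovanillin (3-hydroxy-4-methoxybenzaldehyde) | COc1ccc(C=O)cc1O | starting material
6 | 4-methoxy-3-{4-[2-(3-methoxyphenyl)ethyl]phenoxy}benzaldehyde | COc1ccc(C=O)cc1Oc1ccc(CCc2cccc(OC)c2)cc1 | intermediate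
7 | (4-methoxy-3-{4-[2-(3-methoxyphenyl)ethyl]phenoxy}phenyl)methanol | COc1ccc(CO)cc1Oc1ccc(CCc2cccc(OC)c2)cc1 | intermediate
8 | 4-(bromomethyl)-1-methoxy-2-{4-[2-(3-methoxyphenyl)ethyl]phenoxy}benzene | COc1ccc(CBr)cc1Oc1ccc(CCc2cccc(OC)c2)cc1 | intermediate
9 | 1-(trimethylsilyl)propyne | CC#C[Si](C)(C)C | starting material
10 | 3-lithio-1-(trimethylsilyl)propyne | [Li]CC#C[Si](C)(C)C | intermediate
11 | [4-(4-methoxy-3-{4-[2-(3-methoxyphenyl)ethyl]phenoxy}phenyl)but-1-yn-1-yl]trimethylsilane | C[Si](C)(C)C#CCCc1ccc(OC)c(Oc2ccc(CCc3cccc(OC)c3)cc2)c1 | intermediate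
12 | 4-(but-3-yn-1-yl)-1-methoxy-2-{4-[2-(3-methoxyphenyl)ethyl]phenoxy}benzene | C#CCCc1ccc(OC)c(Oc2ccc(CCc3cccc(OC)c3)cc2)c1 | intermediate
13 | (E)-(2-bromovinyl)trimethylsilane | C[Si](C)(C)/C=C/Br | starting material
14 | chromium hexacarbonyl Cr(CO)6 | O=C=[Cr](=C=O)(=C=O)(=C=O)(=C=O)=C=O | starting material
15 | (E)-2-(trimethylsilyl)vinyllithium | [Li]/C=C/[Si](C)(C)C | intermediate
16 | lithium pentacarbonyl[(E)-1-oxido-3-(trimethylsilyl)prop-2-en-1-ylidene]chromate | [Li+].[O-]C(/C=C/[Si](C)(C)C)=[Cr](=C=O)(=C=O)(=C=O)(=C=O)=C=O | intermediate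
17 | pentacarbonyl[(E)-1-methoxy-3-(trimethylsilyl)prop-2-en-1-ylidene]chromium | COC(/C=C/[Si](C)(C)C)=[Cr](=C=O)(=C=O)(=C=O)(=C=O)=C=O | intermediate
18 | tricarbonyl(η6-arene)chromium complex of 19, metal bound to ring D (written as two parts) | COc1ccc(O[Si](C)(C)C)c(CCc2ccc(OC)c(Oc3ccc(CCc4cccc(OC)c4)cc3)c2)c1.O=C=[Cr](=C=O)=C=O | intermediate
19 | {4-methoxy-2-[2-(4-methoxy-3-{4-[2-(3-methoxyphenyl)ethyl]phenoxy}phenyl)ethyl]phenoxy}trimethylsilane | COc1ccc(O[Si](C)(C)C)c(CCc2ccc(OC)c(Oc3ccc(CCc4cccc(OC)c4)cc3)c2)c1 | intermediate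
20 | 4-methoxy-2-[2-(4-methoxy-3-{4-[2-(3-methoxyphenyl)ethyl]phenoxy}phenyl)ethyl]phenol | COc1ccc(O)c(CCc2ccc(OC)c(Oc3ccc(CCc4cccc(OC)c4)cc3)c2)c1 | intermediate
21 | 2-[2-(4-hydroxy-3-{4-[2-(3-hydroxyphenyl)ethyl]phenoxy}phenyl)ethyl]benzene-1,4-diol | Oc1cccc(CCc2ccc(Oc3cc(CCc4cc(O)ccc4O)ccc3O)cc2)c1 | target

**Step count**
Total step count: 10. Longest linear sequence: 9 (steps 1 to 6, then 8 to 10). Step 7 is a one-step side branch that joins at step 8.

**Steps most likely to fail**

Step 8. The alkenyl carbene complex may decay thermally before it loses CO and captures the alkyne. The metal may also take up a second alkyne unit or oligomerise the alkyne. An incomplete carbon-to-oxygen silyl shift would spread the material over several silylated forms. The fallback gives up building ring D at the metal and buys it instead. It sets out from bromide 8, which is heated with P(OEt)3 (Michaelis–Arbuzov) to give the diethyl benzylphosphonate F1. Horner–Wadsworth–Emmons olefination of F1 with commercial 2,5-dimethoxybenzaldehyde (KOtBu, THF) should give the (E)-stilbene F2. Hydrogenation of F2 (H2, Pd/C, EtOAc) gives the tetramethyl ether F3, and BBr3 in CH2Cl2 brings the sequence back to the route at target 21.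

Step 3. Copper turnover may be slow with an electron-neutral bromide and an ortho-substituted phenoxide that the aldehyde also deactivates, and hydrodebromination may compete. The fallback replaces the halide coupling by an oxidative coupling at room temperature. It sets out from bromide 4, which is converted (n-BuLi, THF, −78 °C; B(OiPr)3; dilute acid) into the arylboronic acid F4. Chan–Lam coupling of F4 with isovanillin 5 (Cu(OAc)2, pyridine, 4 Å molecular sieves, CH2Cl2, air, rt) returns to the route at aldehyde 6.

Step 6. The electron-rich benzylic bromide may ionise or undergo halogen–lithium exchange, which would lead to Wurtz-type dimerisation, and it may degrade before use. The fallback avoids any benzylic halide. It sets out from aldehyde 6, bypassing 7 and 8, with a Horner–Wadsworth–Emmons reaction with triethyl phosphonoacetate (NaH, THF) that gives the ethyl cinnamate F5. Hydrogenation (H2, Pd/C) gives the ethyl propanoate F6, and i-Bu2AlH (CH2Cl2, −78 °C) gives the 3-arylpropanal F7. Seyferth–Gilbert homologation of F7 with the Ohira–Bestmann reagent (dimethyl (1-diazo-2-oxopropyl)phosphonate, K2CO3, MeOH) returns to the route at alkyne 12.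

**Further compounds**
F1 | step 8 | diethyl (4-methoxy-3-{4-[2-(3-methoxyphenyl)ethyl]phenoxy}benzyl)phosphonate | CCOP(=O)(Cc1ccc(OC)c(Oc2ccc(CCc3cccc(OC)c3)cc2)c1)OCC
F2 | step 8 | (E)-1,4-dimethoxy-2-[2-(4-methoxy-3-{4-[2-(3-methoxyphenyl)ethyl]phenoxy}phenyl)ethenyl]benzene | COc1ccc(OC)c(/C=C/c2ccc(OC)c(Oc3ccc(CCc4cccc(OC)c4)cc3)c2)c1
F3 | step 8 | 1,4-dimethoxy-2-[2-(4-methoxy-3-{4-[2-(3-methoxyphenyl)ethyl]phenoxy}phenyl)ethyl]benzene | COc1ccc(OC)c(CCc2ccc(OC)c(Oc3ccc(CCc4cccc(OC)c4)cc3)c2)c1
F4 | step 3 | {4-[2-(3-methoxyphenyl)ethyl]phenyl}boronic acid | COc1cccc(CCc2ccc(B(O)O)cc2)c1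
F5 | step 6 | ethyl (E)-3-(4-methoxy-3-{4-[2-(3-methoxyphenyl)ethyl]phenoxy}phenyl)prop-2-enoate | CCOC(=O)/C=C/c1ccc(OC)c(Oc2ccc(CCc3cccc(OC)c3)cc2)c1
F6 | step 6 | ethyl 3-(4-methoxy-3-{4-[2-(3-methoxyphenyl)ethyl]phenoxy}phenyl)propanoate | CCOC(=O)CCc1ccc(OC)c(Oc2ccc(CCc3cccc(OC)c3)cc2)c1
F7 | step 6 | 3-(4-methoxy-3-{4-[2-(3-methoxyphenyl)ethyl]phenoxy}phenyl)propanal | O=CCCc1ccc(OC)c(Oc2ccc(CCc3cccc(OC)c3)cc2)c1
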